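The last dawn reading, 60.4% of the substrate as target, was the number I built on, since it tells how hard substrate attacks its own target.

the same everywhere: catalyst 17 µM
- dawn: substrate 16 mM; coupling partner 22 mM; run made earlier
- midnight: substrate 47 mM; coupling partner 22 mM; run made earlier
- alder: substrate 12 mM; coupling partner 22.0 mM; time 4.0 h
- birch: substrate 20 mM; coupling partner 22.0 mM; time 4.0 h
- maple: substrate 30 mM; coupling partner 22.0 mM; time 4.0 h

| run | time / min | target / % |
|---|---|---|
| dawn | 30.0 | 54.2 |
| dawn | 60.0 | 59.3 |
| dawn | 90.0 | 60.1 |
| dawn | 120 | 60.4 |
| midnight | 30.0 | 16.0 |
| midnight | 60.0 | 8.8 |
| midnight | 90.0 | 6.2 |
| midnight | 120 | 4.4 |

(standard deviation of a reading: 1 percentage point)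

- a species is counted by the substrate in it: one side product counts as two
- the numbers in the tables scatter by 1 percentage point (one standard deviation)
- steps that have been proposed: substrate + coupling partner + catalyst -> target + catalyst; substrate + target -> side product
- "hardly changes" means that all values lie within two and a half points (for a concentration: within two and a half percent of the largest)

- [target] at the end for alder, birch, maple, in this order
- how the row runs (rises all the way / rises, then falls / falls all the way / hardly changes / falls, then rises)

Two steps were proposed: substrate and coupling partner make target on the catalyst, and substrate with target makes side product. I took both as first order in substrate, with the catalyst folded into the first constant, so substrate multiplies both rates and cancels from their ratio. Loss of target then runs to its making as s × target / partner, where s, the selectivity factor, is the second constant over the first. With x the fraction of partner left, integration gave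

target = partner charge × (x^s − x) / (1 − s).

A balance came next: a target holds one substrate and one partner, a side product two substrates and one partner, so a flask with its substrate fully reacted obeys

substrate charge = 2 × partner used − target.

Dawn changed by 0.3 percentage points between its last readings, less than the scatter of 1 point, so I took it as finished, with 9.66 mM of target. The balance then gave x = 41.7%, and the formula gave s = 0.598, a value read from scattered readings that carries their scatter.

I then looked at both ends. With the partner charge held, a small substrate charge stops at high x, short of the top of the target curve, while a large one runs on to low x, where target is being eaten. The two join where making equals loss, at x = s^(1/(1 − s)) = 27.8%, with target at 10.2 mM. The balance turns that point into the best charge, the substrate charge that, at this partner charge, finishes exactly at the top of the target curve, 21.5 mM.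

The asked 4.0 h is twice dawn's last reading time, and maple's charge lies below twice the partner, so I let all three flasks finish. I tried values of x until the balance returned each charge:

| flask | partner left | charge returned | target |
|---|---|---|---|
| alder | 53.8% | 12.0 mM | 8.33 mM |
| birch | 31.2% | 20.1 mM | 10.2 mM |
| maple | 12.0% | 29.9 mM | 8.83 mM |

The forecast gave 8.3 mM, 10.2 mM and 8.8 mM, rises, then falls, in its words: “The peak is near 20 mM.”

    substrate + coupling partner + catalyst → target + catalyst, rate k1*[substrate]*[coupling partner]*[catalyst]/(1 + ([substrate]/sat1)) (41.0 mM, k = 1.50 × 10⁷ /M²/h)
    substrate + target → side product (k = 130 /M/h)

The flasks gave 8.49 mM, 10.3 mM and 8.74 mM, rises, then falls, with the turn at 21 mM. A fit of one step, with all reacted substrate read as target, answers rises all the way. The best charge of 21.5 mM sorts the flasks: alder, charged below it, ended with 53.4% of its partner left, more than the 27.8% I had reckoned for the top, and maple, charged above it, ended with 12.0%, less than that. Midnight, charged above it too, read 2.07 mM of target at 120 min.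

(The runs were generated by integration with constants of no real substance; the scatter is artificial.)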